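**Retrosynthetic overview**
1. End game: desilylation ⇐ C15 CH2OH → CHO ⇐ C7 isopropenyl → acrylic acid (allylic oxidation, Pinnick) ⇐ reduction of a trans-decalin 1-keto-15-aldehyde.
2. Key disconnection: the ring-fusion bond C5–C10 together with C3–C4, by an intramolecular ionic [4+2] (double Michael) reaction of an open-chain 2-silyloxydiene / enal acetal. Ring B (through C5–C10) and ring A (through C3–C4) close in this one operation, and no carbocycle exists before it.
3. Enabling feature: in ring A the C1 oxygen is para to the formyl-bearing C4. O=C1–C10–C5–C4–C15=O is therefore a 1,5-dicarbonyl spanning the fusion bond (C10 α to C1, C5 β to C15), and C1–C3 are a vinyl ketone. In ring B the C6–O, C7–C and C8–O bonds are all equatorial, so the all-syn chain folds into one chair.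
4. Chain: the C8 ester and the vinyl ketone come from a γ-lactone (vinyl Grignard opening, Shiina esterification). The lactone comes from 1,3-syn reduction of a β-hydroxy ketone made by Fukuyama coupling with a zinc homoenolate.
5. C6/C7 come from a deconjugative Evans syn-aldol of a senecioyl imide with fumaraldehyde mono-acetal.

Key step: step 12

Remark: eudesmane numbering (C1–C15) is used throughout; C10 of all open-chain intermediates is carried as an epimer mixture (drawn without descriptor) because step 11 planarises it, and the target is assumed to be isolable in the open 6-hydroxy-12-acid / 15-aldehyde form that is drawn.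

Step 1
Reactants: 1 (S)-4-benzyloxazolidin-2-one; 2 3-methylbut-2-enoyl chloride
Product: 4 (S)-4-benzyl-3-(3-methylbut-2-enoyl)oxazolidin-2-one, via lithium oxazolidinide 3 (not isolated)
Conditions: n-BuLi, THF, −78 °C; then 2, −78 → 0 °C
Reagents that add atoms: n-butyllithium, [Li]CCCC (lithium only in 3)
Why: Standard N-acylation of a lithiated Evans oxazolidinone by an acid chloride; no stereocentre is formed and the conjugated acyl group is the latent C7/C11–C13 isopropenyl unit.

Step 2
Reactants: 4 (S)-4-benzyl-3-(3-methylbut-2-enoyl)oxazolidin-2-one; 5 (E)-4,4-dimethoxybut-2-enal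
Product: 8 syn-aldol imide (2S,3R), via boron dienolate 6 (not isolated), via boron aldolate 7 (not isolated)
Conditions: Bu2BOTf, Et3N, CH2Cl2, −78 → 0 °C; 5, −78 → 0 °C; then H2O2, MeOH, pH 7 buffer, 0 °C
Reagents that add atoms: dibutylboron triflate, CCCCB(CCCC)OS(=O)(=O)C(F)(F)F (boron only in 6 and 7)
Why: Evans syn-aldol reaction in its deconjugative form: soft enolisation removes a γ-proton to give the (Z)-boron dienolate, which reacts at its α-carbon through a Zimmerman–Traxler chair on the face opposite the benzyl group, so that C7 (S) and C6 (R) are set syn under auxiliary control and the isopropenyl group is released.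

Step 3
Reactants: 8 syn-aldol imide
Product: 9 S-ethyl (2S,3R,4E)-3-hydroxy-6,6-dimethoxy-2-(prop-1-en-2-yl)hex-4-enethioate
Conditions: EtSH, n-BuLi, THF, 0 °C
Reagents that add atoms: ethanethiol, CCS
Why: Thiolate cleavage of the exocyclic imide carbonyl (transthioesterification with release of the auxiliary); the weakly basic thiolate should neither trigger retro-aldol cleavage nor epimerise C7, and no Michael acceptor is present.

Step 4
Reactants: 9 β-hydroxy thioester; 10 methyl 3-bromo-2-methylpropanoate (racemic)
Product: 12 methyl (5S,6R,7E)-6-hydroxy-9,9-dimethoxy-2-methyl-4-oxo-5-(prop-1-en-2-yl)non-7-enoate, via zinc homoenolate 11 (not isolated)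
Conditions: 10, Zn, I2 (cat.), DMA, 70 °C; then 9, PdCl2(PPh3)2 (cat.), toluene, rt
Reagents that add atoms: zinc, [Zn] (only in 11)
Why: Fukuyama coupling: Pd(0) inserts into the C–S bond and the mild zinc homoenolate transfers its alkyl group, a neutral ketone synthesis that should tolerate the free hydroxyl, the acetal and the base-sensitive C7–H; no stereocentre is formed and C10 is deliberately left unassigned.

Step 5
Reactants: 12 hydroxy keto ester
Product: 14 hydroxy lactone (O8–C1 γ-lactone with free 6-OH), via syn-diol ester 13 (not isolated)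
Conditions: Et2BOMe, THF–MeOH, −78 °C; NaBH4; pH 7 buffer, then MeOH azeotrope; DBU (cat.), CH2Cl2, rt
Reagents that add atoms: none
Why: Narasaka–Prasad reduction: the boron chelate of the β-hydroxy ketone is attacked by external hydride axially, opposite the pseudo-axial isopropenyl group, which sets C8 1,3-syn to C6 (all-syn C6/C7/C8 triad), and only the new C8 hydroxyl can reach the ester through a five-membered ring, so the lactonisation tells O8 from O6.

Step 6
Reactants: 14 hydroxy lactone
Product: 15 6-O-TBS lactone
Conditions: TBSOTf, 2,6-lutidine, CH2Cl2, −78 °C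
Reagents that add atoms: tert-butyldimethylsilyl triflate, CC(C)(C)[Si](C)(C)OS(=O)(=O)C(F)(F)F
Why: Silylation of the only free hydroxyl (O6) with a silyl triflate and a hindered pyridine base; at −78 °C O-silylation should be much faster than activation of the dimethyl acetal, and no stereocentre is touched.

Step 7
Reactants: 15 6-O-TBS lactone; 16 vinylmagnesium bromide
Product: 18 γ-hydroxy vinyl ketone (free 8-OH), via magnesium lactolate 17 (not isolated)
Conditions: 16 (1.1 equiv), THF, −78 °C; pH 7 buffer
Reagents that add atoms: none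
Why: Mono-addition of a Grignard reagent to a γ-lactone: the cyclic magnesium lactolate should persist at −78 °C and open only on quench, which holds back a second addition and delivers the C1–C3 vinyl ketone with O8 free; no stereocentre of the triad is touched.

Step 8
Reactants: 19 ethyl 2-(hydroxymethyl)acrylate
Product: 20 ethyl 2-[(tert-butyldimethylsilyloxy)methyl]acrylate
Conditions: TBSCl, imidazole, CH2Cl2, 0 °C → rt
Reagents that add atoms: tert-butyldimethylsilyl chloride, CC(C)(C)[Si](C)(C)Cl
Why: Standard imidazole-promoted silyl ether formation on the primary allylic alcohol; no stereocentre.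

Step 9
Reactants: 20 ethyl 2-[(tert-butyldimethylsilyloxy)methyl]acrylate
Product: 21 2-[(tert-butyldimethylsilyloxy)methyl]acrylic acid
Conditions: LiOH, THF–H2O, 0 °C → rt; then 1 M HCl to pH 4, 0 °C
Reagents that add atoms: lithium hydroxide, [Li+].[OH-]
Why: Saponification of an unhindered ethyl ester under conditions that leave a TBS ether intact; no stereocentre.

Step 10
Reactants: 18 γ-hydroxy vinyl ketone; 21 2-[(tert-butyldimethylsilyloxy)methyl]acrylic acid
Product: 22 8-O-acyl enone acetal
Conditions: MNBA, Et3N, DMAP (cat.), CH2Cl2, 0 °C → rt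
Reagents that add atoms: none
Why: Shiina esterification (MNBA mixed anhydride, acyl transfer by DMAP): the open hydroxy-ketone tautomer is acylated at O8 with retention at C8, and the mild medium should spare the vinyl ketone and the acetal.

Step 11
Reactants: 22 8-O-acyl enone acetal
Product: 23 TES dienol ether (2-silyloxydiene / enal acetal)
Conditions: TESOTf, Et3N, CH2Cl2, −78 → −30 °C; filtration through Et3N-deactivated silica
Reagents that add atoms: triethylsilyl triflate, CC[Si](CC)(CC)OS(=O)(=O)C(F)(F)F
Why: Soft enolisation and O-silylation of a ketone (silyl triflate/amine): C10–H is the only enolisable position, so a single cross-conjugated 2-silyloxydiene regioisomer should form (E/Z mixture), the C10 epimers converge, and the low temperature should keep the acetal un-ionised.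

Step 12
Reactants: 23 TES dienol ether
Product: 25 trans-decalin 1-keto-15-aldehyde (4α-CHO, 5αH, 6α-OTBS, 7β-isopropenyl, 8α-acyloxy, 10β-Me), via cycloadduct enol silane 24 (not isolated)
Conditions: TMSOTf (0.2 equiv), 2,6-di-tert-butyl-4-methylpyridine (0.3 equiv), CH2Cl2 (0.005 M), −78 → −40 °C; then 5 % aq. oxalic acid, THF, 0 °C → rt
Reagents that add atoms: water, O
Why: Proposed new method: catalytic TMSOTf ionises the allylic dimethyl acetal to a vinyl-oxocarbenium ion whose C5 terminus is attacked by C10 of the tethered 2-silyloxydiene (Mukaiyama–Michael-like first bond), the resulting methyl enol ether (C4) closes onto C3 of the O-silylated vinyl ketone, and MeOSiMe3 returns methoxide to C15 so that the silyl triflate turns over, overall a highly asynchronous type-1 intramolecular ionic Diels–Alder reaction. The closest known reaction types are the acid-catalysed ionic Diels–Alder reaction of α,β-unsaturated acetals, the Lewis-acid Diels–Alder/double Mukaiyama–Michael reaction of fully substituted 2-silyloxydienes that builds quaternary carbons, and the intramolecular double Michael reaction; new is their union in one open-chain substrate that creates a quaternary ring-fusion carbon. Ring B closes 6-exo-trig at C5 (bond C5–C10) through a chair in which the C6-OTBS, C7-isopropenyl and C8-acyloxy groups are all equatorial, and ring A closes 6-(enolexo)-endo-trig (bond C4–C3), the two σ-bonds of a [4+2] with a four-atom tether. C5 is set by that chair with attack anti to the allylic C6–O bond (H-5 axial, α), C10 by the endo (oxocarbenium under the diene, tether exo) arrangement that places C1 equatorial and the methyl axial (β, trans-fusion), and C4 by the E-geometry of the dienophile (C15 equatorial, α), which is also the thermodynamic epimer after hydrolysis. Because the C10–C1 bond can rotate after the first bond is made, both enol-silane geometries should converge on the same product. The step needs 1,4- over 1,2-attack (six- versus eight-membered ring), the enol silane rather than the isopropenyl group as nucleophile (far higher nucleophilicity, 5-endo closure for the alkene) and the oxocarbenium ion rather than the C8 acrylate as acceptor (cation versus neutral ester, seven-membered closure), while high dilution and the hindered pyridine suppress intermolecular and proton-mediated paths.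

Step 13
Reactants: 25 trans-decalin 1-keto-15-aldehyde
Product: 26 1β,15-diol
Conditions: NaBH4, MeOH–CH2Cl2, −40 → 0 °C
Reagents that add atoms: none
Why: Borohydride reduction: the aldehyde gives the C15 carbinol and the C1 ketone is attacked axially from the α-face, opposite the angular β-methyl on the neighbouring C10, which sets the equatorial 1β-hydroxyl; the α-substituted acrylate ester and the isolated alkene should not be reduced at this temperature.

Step 14
Reactants: 26 1β,15-diol
Product: 28 12-al (C7 2-propenal unit), via allylic alcohol 27 (not isolated)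
Conditions: SeO2 (cat.), t-BuOOH, CH2Cl2, 0 °C → rt; crude: MnO2, CH2Cl2, rt
Reagents that add atoms: tert-butyl hydroperoxide, CC(C)(C)OO (oxygen relayed by selenium dioxide, O=[Se]=O)
Why: Riley allylic oxidation (ene reaction, then [2,3]-sigmatropic shift) should attack only the electron-rich 1,1-disubstituted C11=C13 alkene at its methyl group and not the electron-poor acrylate, and MnO2 then oxidises only the allylic alcohol, leaving the saturated C1 and C15 carbinols; no stereocentre changes.

Step 15
Reactants: 28 12-al
Product: 29 12-oic acid (C15 still CH2OH)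
Conditions: NaClO2, NaH2PO4, 2-methylbut-2-ene, t-BuOH–H2O, 0 °C
Reagents that add atoms: sodium chlorite, [Na+].[O-]Cl=O
Why: Pinnick oxidation of the 2-substituted acrolein to the acrylic acid with a hypochlorite scavenger; alcohols, alkenes and silyl ethers are inert, and with O6 silylated and O8 acylated no γ-lactone can form.

Step 16
Reactants: 29 12-oic acid
Product: 30 bis-TBS ether of the target (15-al, 12-oic acid)
Conditions: TEMPO (cat.), PhI(OAc)2, CH2Cl2, rt
Reagents that add atoms: none
Why: Oxoammonium (TEMPO/PhI(OAc)2) oxidation, selective for the primary C15 carbinol over the hindered secondary C1 carbinol and stopping at the aldehyde in the absence of water; the equatorial C4 configuration is also the thermodynamic one.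

Step 17
Reactants: 30 bis-TBS ether of the target
Product: 31 target CNP0599450.1
Conditions: HF·pyridine, pyridine, THF, 0 °C → rt; pH 6.5 phosphate buffer work-up
Reagents that add atoms: none
Why: Fluoride-mediated cleavage of both TBS ethers in a pyridine-buffered medium, chosen so that the liberated 6-hydroxyl meets the C12 acid largely as its carboxylate and the trans-fused lactone is not closed; no stereocentre is affected.

**Compound list**
1 | (S)-4-benzyloxazolidin-2-one | O=C1N[C@@H](Cc2ccccc2)CO1 | starting material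
2 | 3-methylbut-2-enoyl chloride | CC(C)=CC(=O)Cl | starting material
3 | lithium (S)-4-benzyl-2-oxooxazolidin-3-ide | O=C1[N-][C@@H](Cc2ccccc2)CO1.[Li+] | intermediate
4 | (S)-4-benzyl-3-(3-methylbut-2-enoyl)oxazolidin-2-one | CC(C)=CC(=O)N1[C@@H](Cc2ccccc2)COC1=O | intermediate
5 | (E)-4,4-dimethoxybut-2-enal (fumaraldehyde mono-dimethyl acetal) | O=C/C=C/C(OC)OC | starting material
6 | (Z)-dibutylboron dienolate of 4 | CC(=C)/C=C(\OB(CCCC)CCCC)N1[C@@H](Cc2ccccc2)COC1=O | intermediate
7 | dibutylboron aldolate of 8 | O=C1OC[C@H](Cc2ccccc2)N1C(=O)[C@@H](C(C)=C)[C@H](OB(CCCC)CCCC)/C=C/C(OC)OC | intermediate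
8 | (S)-4-benzyl-3-[(2S,3R,4E)-3-hydroxy-6,6-dimethoxy-2-(prop-1-en-2-yl)hex-4-enoyl]oxazolidin-2-one | O=C1OC[C@H](Cc2ccccc2)N1C(=O)[C@@H](C(C)=C)[C@H](O)/C=C/C(OC)OC | intermediate
9 | S-ethyl (2S,3R,4E)-3-hydroxy-6,6-dimethoxy-2-(prop-1-en-2-yl)hex-4-enethioate | CCSC(=O)[C@@H](C(C)=C)[C@H](O)/C=C/C(OC)OC | intermediate
10 | methyl 3-bromo-2-methylpropanoate (racemic) | COC(=O)C(C)CBr | starting material
11 | (3-methoxy-2-methyl-3-oxopropyl)zinc bromide | COC(=O)C(C)C[Zn]Br | intermediate
12 | methyl (5S,6R,7E)-6-hydroxy-9,9-dimethoxy-2-methyl-4-oxo-5-(prop-1-en-2-yl)non-7-enoate, C2 (= C10) epimers | COC(=O)C(C)CC(=O)[C@@H](C(C)=C)[C@H](O)/C=C/C(OC)OC | intermediate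
13 | methyl (4S,5R,6R,7E)-4,6-dihydroxy-9,9-dimethoxy-2-methyl-5-(prop-1-en-2-yl)non-7-enoate, all-syn triad | COC(=O)C(C)C[C@H](O)[C@@H](C(C)=C)[C@H](O)/C=C/C(OC)OC | intermediate
14 | (5S)-5-[(3S,4R,5E)-4-hydroxy-7,7-dimethoxy-2-methylhepta-1,5-dien-3-yl]-3-methyloxolan-2-one | CC1C[C@H](OC1=O)[C@@H](C(C)=C)[C@H](O)/C=C/C(OC)OC | intermediate
15 | TBS ether of 14 at O6 | CC1C[C@H](OC1=O)[C@@H](C(C)=C)[C@H](O[Si](C)(C)C(C)(C)C)/C=C/C(OC)OC | intermediate
16 | vinylmagnesium bromide | C=C[Mg]Br | starting material
17 | bromomagnesium 2-vinyl lactolate from 15 | CC1C[C@H](OC1(C=C)O[Mg]Br)[C@@H](C(C)=C)[C@H](O[Si](C)(C)C(C)(C)C)/C=C/C(OC)OC | intermediate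
18 | open-chain C1 vinyl ketone with free 8-OH, 6-OTBS, 7-isopropenyl (all-syn), E-C4=C5, C15 dimethyl acetal | C=CC(=O)C(C)C[C@H](O)[C@@H](C(C)=C)[C@H](O[Si](C)(C)C(C)(C)C)/C=C/C(OC)OC | intermediate
19 | ethyl 2-(hydroxymethyl)acrylate | C=C(CO)C(=O)OCC | starting material
20 | ethyl 2-[(tert-butyldimethylsilyloxy)methyl]acrylate | C=C(CO[Si](C)(C)C(C)(C)C)C(=O)OCC | intermediate
21 | 2-[(tert-butyldimethylsilyloxy)methyl]acrylic acid | C=C(CO[Si](C)(C)C(C)(C)C)C(=O)O | intermediate
22 | 8-O-[2-(TBSO-methyl)acryloyl] derivative of 18 | C=CC(=O)C(C)C[C@H](OC(=O)C(=C)CO[Si](C)(C)C(C)(C)C)[C@@H](C(C)=C)[C@H](O[Si](C)(C)C(C)(C)C)/C=C/C(OC)OC | intermediate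
23 | C1 triethylsilyl dienol ether of 22 (C1=C10 E/Z mixture) | C=CC(O[Si](CC)(CC)CC)=C(C)C[C@H](OC(=O)C(=C)CO[Si](C)(C)C(C)(C)C)[C@@H](C(C)=C)[C@H](O[Si](C)(C)C(C)(C)C)/C=C/C(OC)OC | intermediate
24 | trans-fused cycloadduct: C1(OTES)=C2 enol silane, 4α-CH(OMe)2, 5αH, 10β-Me | C=C(CO[Si](C)(C)C(C)(C)C)C(=O)O[C@H]1C[C@]2(C)[C@@H]([C@@H](O[Si](C)(C)C(C)(C)C)[C@@H]1C(=C)C)[C@H](C(OC)OC)CC=C2O[Si](CC)(CC)CC | intermediate
25 | 1-oxo-15-al trans-decalin: 4α-CHO, 5αH, 6α-OTBS, 7β-isopropenyl (7αH), 8α-acyloxy, 10β-Me | C=C(CO[Si](C)(C)C(C)(C)C)C(=O)O[C@H]1C[C@]2(C)[C@@H]([C@@H](O[Si](C)(C)C(C)(C)C)[C@@H]1C(=C)C)[C@H](C=O)CCC2=O | intermediate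
26 | 1β-hydroxy-15-hydroxy analogue of 25 | C=C(CO[Si](C)(C)C(C)(C)C)C(=O)O[C@H]1C[C@]2(C)[C@@H]([C@@H](O[Si](C)(C)C(C)(C)C)[C@@H]1C(=C)C)[C@H](CO)CC[C@H]2O | intermediate
27 | 12-hydroxy derivative of 26 (C7 2-(hydroxymethyl)vinyl) | C=C(CO[Si](C)(C)C(C)(C)C)C(=O)O[C@H]1C[C@]2(C)[C@@H]([C@@H](O[Si](C)(C)C(C)(C)C)[C@@H]1C(=C)CO)[C@H](CO)CC[C@H]2O | intermediate
28 | 12-al (C7 1-formylvinyl), 1β,15-diol | C=C(CO[Si](C)(C)C(C)(C)C)C(=O)O[C@H]1C[C@]2(C)[C@@H]([C@@H](O[Si](C)(C)C(C)(C)C)[C@@H]1C(=C)C=O)[C@H](CO)CC[C@H]2O | intermediate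
29 | 12-oic acid, 1β,15-diol | C=C(CO[Si](C)(C)C(C)(C)C)C(=O)O[C@H]1C[C@]2(C)[C@@H]([C@@H](O[Si](C)(C)C(C)(C)C)[C@@H]1C(=C)C(=O)O)[C@H](CO)CC[C@H]2O | intermediate
30 | 6-O,4'-O-bis-TBS ether of the target | C=C(CO[Si](C)(C)C(C)(C)C)C(=O)O[C@H]1C[C@]2(C)[C@@H]([C@@H](O[Si](C)(C)C(C)(C)C)[C@@H]1C(=C)C(=O)O)[C@H](C=O)CC[C@H]2O | intermediate
31 | CNP0599450.1: (1R,4R,5S,6R,7S,8S,10R)-1β,6α-dihydroxy-8α-[2-(hydroxymethyl)acryloyloxy]-15-oxoeudesm-11(13)-en-12-oic acid | C=C(CO)C(=O)O[C@H]1C[C@]2(C)[C@@H]([C@@H](O)[C@@H]1C(=C)C(=O)O)[C@H](C=O)CC[C@H]2O | target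

**Step count**
Total step count: 17. Longest linear sequence: 15 (steps 1–7 and 10–17; steps 8–9 make the side-chain acid).

**Steps most likely to fail**

1. Step 12 (Proposed new method). Four processes may interfere:
   - loss of the C6 proton from the vinyl-oxocarbenium ion, which would give a dienol ether;
   - protodesilylation of the enol silane before the C–C bond forms;
   - intermolecular addition;
   - insufficient endo/exo discrimination, which would erode the trans ring fusion.

   The fallback uses known chemistry, sets out from 22 and comes back at 25. The allylic acetal of 22 is hydrolysed (PPTS, acetone–H2O, rt) to the keto enal F1. The vinyl ketone of F1 is converted with TBSOTf/Et3N (CH2Cl2, −78 °C) into the isolable TBS dienol ether enal F2. A conventional type-1 intramolecular Diels–Alder reaction of the 2-silyloxydiene with the neutral enal (Me2AlCl, CH2Cl2, −78 °C, or toluene, 110 °C) gives the TBS enol ether aldehyde F3. Brief HF·pyridine (THF, 0 °C) cleaves the enol silane to 25.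

2. Step 14. The ene reaction may be slow at the isopropenyl group, which is flanked by the C6 silyl ether and the C8 ester. Abstraction of the tertiary allylic C7–H may compete with abstraction of a methyl hydrogen, and the primary silyl ether may be lost in the acidic medium. The fallback sets out from 26 and comes back at 28. Ene-type chlorination with hypochlorous acid (Ca(OCl)2, solid CO2, CH2Cl2–H2O, 0 °C) gives the allylic chloride F4. Amine-oxide oxidation of this activated halide (N-methylmorpholine N-oxide, KI cat., MeCN, rt) then delivers the enal 28. Carbon–oxygen bond formation is thus moved from a selenium ene/[2,3] process to a substitution.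

3. Step 17. Once O6 is freed, lactonisation onto the C12 acid (trans-fused 6,12-olide) or lactol formation with C15 may occur in the acidic fluoride medium. Removal of the hindered C6 silyl ether may also be slow. The fallback sets out from 30 and comes back at 31.
   - The acid is first masked (allyl bromide, KHCO3, DMF, rt) as the allyl ester F5.
   - HF·pyridine then removes both silyl groups to give the hydroxy allyl ester F6, which lacks an acid to lactonise.
   - The acid is released last under neutral conditions by Pd(0)-catalysed allyl transfer (Pd(PPh3)4, N-methylaniline, THF, rt) to give 31.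

**Further compounds**
F1 | step 12 | keto enal (free C15 aldehyde of 22) | C=CC(=O)C(C)C[C@H](OC(=O)C(=C)CO[Si](C)(C)C(C)(C)C)[C@@H](C(C)=C)[C@H](O[Si](C)(C)C(C)(C)C)/C=C/C=O
F2 | step 12 | TBS dienol ether enal | C=CC(O[Si](C)(C)C(C)(C)C)=C(C)C[C@H](OC(=O)C(=C)CO[Si](C)(C)C(C)(C)C)[C@@H](C(C)=C)[C@H](O[Si](C)(C)C(C)(C)C)/C=C/C=O
F3 | step 12 | TBS enol ether aldehyde (trans-decalin cycloadduct) | C=C(CO[Si](C)(C)C(C)(C)C)C(=O)O[C@H]1C[C@]2(C)[C@@H]([C@@H](O[Si](C)(C)C(C)(C)C)[C@@H]1C(=C)C)[C@H](C=O)CC=C2O[Si](C)(C)C(C)(C)C
F4 | step 14 | allylic chloride (12-chloro derivative of 26) | C=C(CO[Si](C)(C)C(C)(C)C)C(=O)O[C@H]1C[C@]2(C)[C@@H]([C@@H](O[Si](C)(C)C(C)(C)C)[C@@H]1C(=C)CCl)[C@H](CO)CC[C@H]2O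
F5 | step 17 | allyl ester of 30 | C=C(CO[Si](C)(C)C(C)(C)C)C(=O)O[C@H]1C[C@]2(C)[C@@H]([C@@H](O[Si](C)(C)C(C)(C)C)[C@@H]1C(=C)C(=O)OCC=C)[C@H](C=O)CC[C@H]2O
F6 | step 17 | allyl ester of the target | C=C(CO)C(=O)O[C@H]1C[C@]2(C)[C@@H]([C@@H](O)[C@@H]1C(=C)C(=O)OCC=C)[C@H](C=O)CC[C@H]2O
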